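**Plan**

1. Numbering is that of germacrane (ring C1–C10; C11, C12, C13 on C7; C14 on C10; C15 on C4). The retrosynthesis cuts first the lactone bonds O–C6 and C11–C12 (both to one CO2), then the C8 angelate, then C5=C6 (ring-closing metathesis) and C1=C10 (aldol–dehydration). This leaves West aldehyde 8 (C1–C5, C15) and East lactone 17 (C6–C11, C13, C14).
2. Enabling feature: C15–OH, the C4=C5 alkene and the lactone oxygen on C6 form a 1,4-dioxygenated but-2-ene, the imprint of a syn-1,4 opening of a 4,15-epoxy-5-ene. With an alkenylboronate at C11, CO2 can be stitched between C11 and C6, so that the α-methylene γ-lactone ring, the C6 stereocentre, the ring-cis C4=C5 alkene and the free C15 hydroxyl appear together.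
3. Forward order: 8 and 17 are joined at C1=C10; the ten-membered carbocycle closes at C5=C6 while C8–O and C14 are still tied up as a temporary γ-lactone. That lactone is reduced away, C14–OH is silylated, C8–OH is angeloylated, the CO2 step builds the 12,6-lactone, and desilylation ends the route.
4. Stereochemistry: C7 and C8 from an auxiliary-controlled syn aldol; the helper centre C4 from a tartrate-controlled epoxidation; C6 from C4 by double inversion at palladium; C1=C10 from E1cB elimination, C5=C6 and C4=C5 from the ring; the angelate geometry from angelic acid.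

Key step: step 16

**Route**

Step 1
Reactants: 1 5-bromo-2-methylpent-2-ene; 2 prop-2-yn-1-ol
Product: 4 6-methyl-2-methylidenehept-5-en-1-ol, via homoprenylmagnesium bromide 3 (not isolated)
Conditions: Mg, THF, 40 °C; then 2, CuI (10 mol %), Et2O, −10 °C → rt; aq NH4Cl
Reagents that add atoms: none
Why: Copper-catalysed carbomagnesiation of propargyl alcohol, in which the magnesium alkoxide directs anti-addition of the alkyl Grignard reagent to the internal alkyne carbon, so that protonation should give the 2-substituted allylic alcohol.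

Step 2
Reactants: 4 6-methyl-2-methylidenehept-5-en-1-ol
Product: 5 [(2R)-2-(4-methylpent-3-en-1-yl)oxiran-2-yl]methanol
Conditions: Ti(OiPr)4 (10 mol %), D-(−)-diisopropyl tartrate (12 mol %), t-BuOOH, 4 Å molecular sieves, CH2Cl2, −20 °C
Reagents that add atoms: tert-butyl hydroperoxide, CC(C)(C)OO
Why: Sharpless asymmetric epoxidation, in which the D-(−)-tartrate–titanium complex delivers oxygen to one face of the 2-substituted allylic alcohol and should set the quaternary C4 centre as R, while the isolated trisubstituted alkene has no directing hydroxyl and stays untouched.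

Step 3
Reactants: 5 [(2R)-2-(4-methylpent-3-en-1-yl)oxiran-2-yl]methanol
Product: 6 (2S)-2-(4-methylpent-3-en-1-yl)oxirane-2-carbaldehyde
Conditions: Dess–Martin periodinane, pyridine, CH2Cl2, 0 °C → rt
Reagents that add atoms: none
Why: Dess–Martin oxidation of the primary alcohol under buffered conditions that should leave the epoxide intact; the α-carbon is quaternary and cannot epimerise (the descriptor changes only because the priorities change).

Step 4
Reactants: 6 (2S)-2-(4-methylpent-3-en-1-yl)oxirane-2-carbaldehyde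
Product: 7 (2R)-2-ethenyl-2-(4-methylpent-3-en-1-yl)oxirane
Conditions: Ph3PCH3Br, KOt-Bu, THF, 0 °C; then 6, −78 → 0 °C
Reagents that add atoms: methyltriphenylphosphonium bromide, C[P+](c1ccccc1)(c1ccccc1)c1ccccc1.[Br-]
Why: Wittig methylenation of a non-enolisable α-epoxy aldehyde should give the vinyl epoxide (C5=CH2) without touching C4.

Step 5
Reactants: 7 (2R)-2-ethenyl-2-(4-methylpent-3-en-1-yl)oxirane
Product: 8 3-[(2R)-2-ethenyloxiran-2-yl]propanal
Conditions: O3, CH2Cl2, −78 °C (Sudan Red 7B end point); then Me2S, −78 °C → rt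
Reagents that add atoms: ozone, [O-][O+]=O
Why: Chemoselective ozonolysis, since the electron-rich trisubstituted alkene reacts far faster than the vinyl group deactivated by the neighbouring epoxide oxygen, so that titration to the indicator end point should cleave only the isopropylidene terminus to the C1 aldehyde.

Step 6
Reactants: 9 (4S)-4-benzyl-1,3-thiazolidine-2-thione; 10 but-3-enoic acid
Product: 11 1-[(4S)-4-benzyl-2-sulfanylidene-1,3-thiazolidin-3-yl]but-3-en-1-one
Conditions: DCC, DMAP (5 mol %), CH2Cl2, −10 °C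
Reagents that add atoms: none
Why: Carbodiimide-mediated N-acylation of the thiazolidinethione; low temperature and only catalytic DMAP should keep the β,γ-alkene out of conjugation.

Step 7
Reactants: 11 1-[(4S)-4-benzyl-2-sulfanylidene-1,3-thiazolidin-3-yl]but-3-en-1-one; 12 methyl 4-oxobutanoate
Product: 14 (5R)-5-{(2S)-1-[(4S)-4-benzyl-2-sulfanylidene-1,3-thiazolidin-3-yl]-1-oxobut-3-en-2-yl}oxolan-2-one, via aldol adduct 13 (not isolated)
Conditions: TiCl4 (1.05 equiv), i-Pr2NEt (1.1 equiv), N-methylpyrrolidinone (1.0 equiv), CH2Cl2, 0 → −78 °C; 12; aq NH4Cl; then PPTS (10 mol %), CH2Cl2, rt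
Reagents that add atoms: none
Why: Titanium enolate aldol of an N-acylthiazolidinethione (Crimmins aldol), in which the Z-dienolate reacts at its α-carbon through a non-chelated chair transition state with one face shielded by the benzyl group of the (S)-auxiliary, which should give the Evans syn adduct (C7 S, C8 R) before the γ-hydroxy ester closes to the γ-lactone under mild acid.

Step 8
Reactants: 14 (5R)-5-{(2S)-1-[(4S)-4-benzyl-2-sulfanylidene-1,3-thiazolidin-3-yl]-1-oxobut-3-en-2-yl}oxolan-2-one
Product: 15 (2S)-2-[(2R)-5-oxooxolan-2-yl]but-3-enal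
Conditions: i-Bu2AlH (1.1 equiv), CH2Cl2, −78 °C, 10 min; aq potassium sodium tartrate
Reagents that add atoms: none
Why: Reductive cleavage of the N-acylthiazolidinethione, whose carbonyl is far more electrophilic than that of the lactone, so that one equivalent of hydride at −78 °C should stop at the aldehyde and release the auxiliary.

Step 9
Reactants: 15 (2S)-2-[(2R)-5-oxooxolan-2-yl]but-3-enal
Product: 16 (5R)-5-[(3R)-pent-1-en-4-yn-3-yl]oxolan-2-one
Conditions: Me3SiCHN2, LiN(i-Pr)2, THF, −78 → 0 °C
Reagents that add atoms: trimethylsilyldiazomethane, C[Si](C)(C)C=[N+]=[N-]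
Why: Colvin rearrangement, in which fast carbonyl addition at −78 °C, Peterson-type loss of silanolate and a 1,2-hydride shift of the alkylidene carbene give the terminal alkyne (C13 added) under conditions that should be too cold and brief to epimerise C7.

Step 10
Reactants: 16 (5R)-5-[(3R)-pent-1-en-4-yn-3-yl]oxolan-2-one
Product: 17 (5R)-5-[(3R)-2-(4,4,5,5-tetramethyl-1,3,2-dioxaborolan-2-yl)penta-1,4-dien-3-yl]oxolan-2-one
Conditions: CuCl (5 mol %), 1,3-dimesitylimidazolinium chloride (5 mol %), NaOt-Bu (10 mol %), B2pin2, MeOH, THF, −15 °C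
Reagents that add atoms: bis(pinacolato)diboron, CC1(C)OB(OC1(C)C)B1OC(C)(C)C(C)(C)O1
Why: Carbene–copper-catalysed protoboration of a terminal alkyne (syn Cu–B addition, then protonolysis by methanol), in which the N-aryl carbene ligand and the electron-withdrawing propargylic and homopropargylic substituents should send boron to the internal carbon C11, the alkyne reacting much faster than the isolated alkene.

Step 11
Reactants: 17 (5R)-5-[(3R)-2-(4,4,5,5-tetramethyl-1,3,2-dioxaborolan-2-yl)penta-1,4-dien-3-yl]oxolan-2-one; 8 3-[(2R)-2-ethenyloxiran-2-yl]propanal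
Product: 20 (3E,5R)-3-{3-[(2R)-2-ethenyloxiran-2-yl]propylidene}-5-[(3R)-2-(4,4,5,5-tetramethyl-1,3,2-dioxaborolan-2-yl)penta-1,4-dien-3-yl]oxolan-2-one, via lithium aldolate 18 (not isolated), via mesylate 19 (not isolated)
Conditions: LiN(i-Pr)2 (1.05 equiv), THF, −78 °C; 8; MsCl, −78 → 0 °C; DBU, 0 °C → rt
Reagents that add atoms: none
Why: Aldol addition of the lactone lithium enolate (its α-protons are far more acidic than the doubly allylic C7–H) followed by mesylation and E1cB elimination, which should give mainly the thermodynamically preferred E-alkylidene lactone with C2 cis to C9.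

Step 12
Reactants: 20 (3E,5R)-3-{3-[(2R)-2-ethenyloxiran-2-yl]propylidene}-5-[(3R)-2-(4,4,5,5-tetramethyl-1,3,2-dioxaborolan-2-yl)penta-1,4-dien-3-yl]oxolan-2-one
Product: 21 (4R,7R,8R)-4,15-epoxy-11-(pinacolboryl)-12-norgermacra-1(10),5,11(13)-trien-14,8-olide (1(10)E; 5Z)
Conditions: second-generation Grubbs catalyst RuCl2(=CHPh)(H2IMes)(PCy3) (10 mol %), toluene (1 mM), 80 °C
Reagents that add atoms: none
Why: Ring-closing metathesis of the two monosubstituted vinyl groups, which should give the ten-membered ring with a cis C5=C6 alkene (the trans isomer is too strained); the hindered 1,1-disubstituted vinylboronate stays out, and the lactone bridge makes C1=C10 an electron-poor enoate whose reaction with the C6 carbene would need a bridgehead alkene, which blocks truncation to a cyclopentene.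

Step 13
Reactants: 21 (4R,7R,8R)-4,15-epoxy-11-(pinacolboryl)-12-norgermacra-1(10),5,11(13)-trien-14,8-olide
Product: 22 (4R,7R,8R)-4,15-epoxy-11-(pinacolboryl)-12-norgermacra-1(10),5,11(13)-triene-8,14-diol
Conditions: i-Bu2AlH (4 equiv), THF, −78 → −40 °C; aq potassium sodium tartrate
Reagents that add atoms: none
Why: 1,2-Reduction of the α-alkylidene lactone by the aluminium hydride removes the temporary ring and releases the C14 allylic alcohol and the C8 alcohol; at low temperature in THF the reagent should not open the vinyl epoxide or attack the boronate.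

Step 14
Reactants: 22 (4R,7R,8R)-4,15-epoxy-11-(pinacolboryl)-12-norgermacra-1(10),5,11(13)-triene-8,14-diol
Product: 23 (4R,7R,8R)-14-(tert-butyldimethylsilyloxy)-4,15-epoxy-11-(pinacolboryl)-12-norgermacra-1(10),5,11(13)-trien-8-ol
Conditions: TBSCl (1.05 equiv), imidazole, CH2Cl2, −20 → 0 °C
Reagents that add atoms: tert-butyldimethylsilyl chloride, CC(C)(C)[Si](C)(C)Cl
Why: Selective silylation of the primary allylic alcohol over the hindered secondary C8 alcohol on steric grounds.

Step 15
Reactants: 23 (4R,7R,8R)-14-(tert-butyldimethylsilyloxy)-4,15-epoxy-11-(pinacolboryl)-12-norgermacra-1(10),5,11(13)-trien-8-ol; 24 angelic acid [(2Z)-2-methylbut-2-enoic acid]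
Product: 26 (4R,7R,8R)-8-angeloyloxy-14-(tert-butyldimethylsilyloxy)-4,15-epoxy-11-(pinacolboryl)-12-norgermacra-1(10),5,11(13)-triene, via mixed anhydride 25 (not isolated)
Conditions: 24, 2,4,6-trichlorobenzoyl chloride, Et3N, toluene, rt; then 23, toluene, 75 °C
Reagents that add atoms: none
Why: Yamaguchi-type esterification through the 2,4,6-trichlorobenzoyl mixed anhydride without DMAP, conditions under which the Z-configured angelate should not isomerise to the tiglate.

Step 16
Reactants: 26 (4R,7R,8R)-8-angeloyloxy-14-(tert-butyldimethylsilyloxy)-4,15-epoxy-11-(pinacolboryl)-12-norgermacra-1(10),5,11(13)-triene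
Product: 28 (6R,7R,8R)-8-angeloyloxy-14-(tert-butyldimethylsilyloxy)-15-hydroxygermacra-1(10),4,11(13)-trien-12,6-olide, via potassium acrylate 27 (not isolated)
Conditions: (IPr)CuCl (5 mol %; IPr = 1,3-bis(2,6-diisopropylphenyl)imidazol-2-ylidene), KOt-Bu (1.1 equiv), CO2 (1 atm), THF, 60 °C; then Ar purge, Pd(PPh3)4 (5 mol %), rt; aq NH4Cl
Reagents that add atoms: carbon dioxide, O=C=O
Why: tert-Butoxide adds to boron, the borate transmetalates to the carbene–copper centre, CO2 inserts into the Cu–C(sp2) bond and potassium acrylate 27 is released (C11–C12 formed); zerovalent palladium then ionises the 4,15-epoxide anti to the C4–O bond to a π-allyl palladium alkoxide spanning C4–C5–C6, which the tethered carboxylate attacks at C6 on the face opposite to palladium (O–C6 formed). The closest known reaction types are the carbene–copper-catalysed carboxylation of alkenylboronic esters with CO2 and the palladium-catalysed syn-1,4-addition of carboxylic acids to cyclic 1,3-diene monoepoxides (Tsuji–Trost). The γ-lactone closes by 5-exo attack of oxygen on the allyl terminus C6, which is preferred over attack at the fully substituted C4 that would give a seven-membered ring. The new C6 stereocentre is fixed by the C4 epoxide configuration through double inversion (4R gives 6R, the trans-fused lactone), and the C4=C5 geometry by the anti,anti π-allyl that the ten-membered ring enforces (C3 and C7 both inside), which also leaves C15 as the free alcohol. The step needs the two catalysts to act in sequence, which is secured by adding palladium only after carboxylation is complete and CO2 is purged, so that neither boronate–allyl coupling nor cyclic carbonate formation can compete; under CO2 the tert-butoxide is buffered as its carbonate, which should protect the angelate.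

Step 17
Reactants: 28 (6R,7R,8R)-8-angeloyloxy-14-(tert-butyldimethylsilyloxy)-15-hydroxygermacra-1(10),4,11(13)-trien-12,6-olide
Product: 29 (6R,7R,8R)-8-angeloyloxy-14,15-dihydroxygermacra-1(10),4,11(13)-trien-12,6-olide (target)
Conditions: HF·pyridine, pyridine, THF, 0 °C → rt
Reagents that add atoms: none
Why: Fluoride cleavage of the primary allylic silyl ether under buffered conditions that should leave the α-methylene lactone, the angelate and the allylic C–O bonds untouched.

**Compound list**

1 | 5-bromo-2-methylpent-2-ene | CC(C)=CCCBr | starting material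
2 | prop-2-yn-1-ol | C#CCO | starting material
3 | (4-methylpent-3-en-1-yl)magnesium bromide (homoprenylmagnesium bromide) | CC(C)=CCC[Mg]Br | intermediate
4 | 6-methyl-2-methylidenehept-5-en-1-ol | C=C(CO)CCC=C(C)C | intermediate
5 | [(2R)-2-(4-methylpent-3-en-1-yl)oxiran-2-yl]methanol | OC[C@]1(CCC=C(C)C)CO1 | intermediate
6 | (2S)-2-(4-methylpent-3-en-1-yl)oxirane-2-carbaldehyde | O=C[C@]1(CCC=C(C)C)CO1 | intermediate
7 | (2R)-2-ethenyl-2-(4-methylpent-3-en-1-yl)oxirane | C=C[C@]1(CCC=C(C)C)CO1 | intermediate
8 | 3-[(2R)-2-ethenyloxiran-2-yl]propanal | C=C[C@]1(CCC=O)CO1 | intermediate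
9 | (4S)-4-benzyl-1,3-thiazolidine-2-thione | S=C1N[C@@H](Cc2ccccc2)CS1 | starting material
10 | but-3-enoic acid | C=CCC(=O)O | starting material
11 | 1-[(4S)-4-benzyl-2-sulfanylidene-1,3-thiazolidin-3-yl]but-3-en-1-one | C=CCC(=O)N1C(=S)SC[C@@H]1Cc1ccccc1 | intermediate
12 | methyl 4-oxobutanoate | COC(=O)CCC=O | starting material
13 | methyl (4R,5S)-5-[(4S)-4-benzyl-2-sulfanylidene-1,3-thiazolidine-3-carbonyl]-4-hydroxyhept-6-enoate (aldol adduct) | C=C[C@@H]([C@H](O)CCC(=O)OC)C(=O)N1C(=S)SC[C@@H]1Cc1ccccc1 | intermediate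
14 | (5R)-5-{(2S)-1-[(4S)-4-benzyl-2-sulfanylidene-1,3-thiazolidin-3-yl]-1-oxobut-3-en-2-yl}oxolan-2-one | C=C[C@@H]([C@H]1CCC(=O)O1)C(=O)N1C(=S)SC[C@@H]1Cc1ccccc1 | intermediate
15 | (2S)-2-[(2R)-5-oxooxolan-2-yl]but-3-enal | C=C[C@@H]([C@H]1CCC(=O)O1)C=O | intermediate
16 | (5R)-5-[(3R)-pent-1-en-4-yn-3-yl]oxolan-2-one | C=C[C@@H]([C@H]1CCC(=O)O1)C#C | intermediate
17 | (5R)-5-[(3R)-2-(4,4,5,5-tetramethyl-1,3,2-dioxaborolan-2-yl)penta-1,4-dien-3-yl]oxolan-2-one | C=C[C@@H]([C@H]1CCC(=O)O1)C(=C)B1OC(C)(C)C(C)(C)O1 | intermediate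
18 | lithium aldolate of 17 and 8: lithium alkoxide of (5R)-3-{3-[(2R)-2-ethenyloxiran-2-yl]-1-hydroxypropyl}-5-[(3R)-2-(pinacolboryl)penta-1,4-dien-3-yl]oxolan-2-one, mixture at the two new centres | C=C[C@@H]([C@H]1CC(C(O[Li])CC[C@@]2(C=C)CO2)C(=O)O1)C(=C)B1OC(C)(C)C(C)(C)O1 | intermediate
19 | methanesulfonate of the aldol adduct in 18, mixture at the two new centres | C=C[C@@H]([C@H]1CC(C(OS(C)(=O)=O)CC[C@@]2(C=C)CO2)C(=O)O1)C(=C)B1OC(C)(C)C(C)(C)O1 | intermediate
20 | (3E,5R)-3-{3-[(2R)-2-ethenyloxiran-2-yl]propylidene}-5-[(3R)-2-(4,4,5,5-tetramethyl-1,3,2-dioxaborolan-2-yl)penta-1,4-dien-3-yl]oxolan-2-one | C=C[C@@H]([C@H]1C/C(=C\CC[C@@]2(C=C)CO2)C(=O)O1)C(=C)B1OC(C)(C)C(C)(C)O1 | intermediate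
21 | (4R,7R,8R)-4,15-epoxy-11-(pinacolboryl)-12-norgermacra-1(10),5,11(13)-trien-14,8-olide, 1(10)E and 5Z (bridged macrocyclic lactone) | C=C(B1OC(C)(C)C(C)(C)O1)[C@H]1/C=C\[C@@]2(CO2)CC/C=C3\C[C@H]1OC3=O | intermediate
22 | (4R,7R,8R)-4,15-epoxy-11-(pinacolboryl)-12-norgermacra-1(10),5,11(13)-triene-8,14-diol, 1(10)E and 5Z | C=C(B1OC(C)(C)C(C)(C)O1)[C@H]1/C=C\[C@@]2(CO2)CC/C=C(/CO)C[C@H]1O | intermediate
23 | (4R,7R,8R)-14-(tert-butyldimethylsilyloxy)-4,15-epoxy-11-(pinacolboryl)-12-norgermacra-1(10),5,11(13)-trien-8-ol | C=C(B1OC(C)(C)C(C)(C)O1)[C@H]1/C=C\[C@@]2(CO2)CC/C=C(/CO[Si](C)(C)C(C)(C)C)C[C@H]1O | intermediate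
24 | angelic acid, (2Z)-2-methylbut-2-enoic acid | C/C=C(/C)C(=O)O | starting material
25 | (2Z)-2-methylbut-2-enoic 2,4,6-trichlorobenzoic anhydride | C/C=C(/C)C(=O)OC(=O)c1c(Cl)cc(Cl)cc1Cl | intermediate
26 | (4R,7R,8R)-8-angeloyloxy-14-(tert-butyldimethylsilyloxy)-4,15-epoxy-11-(pinacolboryl)-12-norgermacra-1(10),5,11(13)-triene, 1(10)E and 5Z | C=C(B1OC(C)(C)C(C)(C)O1)[C@H]1/C=C\[C@@]2(CO2)CC/C=C(/CO[Si](C)(C)C(C)(C)C)C[C@H]1OC(=O)/C(C)=C\C | intermediate
27 | potassium (4R,7R,8R)-8-angeloyloxy-14-(tert-butyldimethylsilyloxy)-4,15-epoxygermacra-1(10),5,11(13)-trien-12-oate | C=C(C(=O)[O-])[C@H]1/C=C\[C@@]2(CO2)CC/C=C(/CO[Si](C)(C)C(C)(C)C)C[C@H]1OC(=O)/C(C)=C\C.[K+] | intermediate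
28 | (6R,7R,8R)-8-angeloyloxy-14-(tert-butyldimethylsilyloxy)-15-hydroxygermacra-1(10),4,11(13)-trien-12,6-olide | C=C1C(=O)O[C@@H]2/C=C(/CO)CC/C=C(/CO[Si](C)(C)C(C)(C)C)C[C@@H](OC(=O)/C(C)=C\C)[C@@H]12 | intermediate
29 | (6R,7R,8R)-8-angeloyloxy-14,15-dihydroxygermacra-1(10),4,11(13)-trien-12,6-olide, both ring alkenes cis within the ring (1(10)E,4E by CIP), trans-fused lactone | C=C1C(=O)O[C@@H]2/C=C(/CO)CC/C=C(/CO)C[C@@H](OC(=O)/C(C)=C\C)[C@@H]12 | target

**Count and risks**

Total: 17 steps. Longest linear sequence: 12 steps (steps 6–17; the branch through steps 1–5 and 11–17 is equally long).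

Step 16 (CO2 lactonisation). What may go wrong: slow transmetalation of the hindered 1,1-disubstituted alkenylboronate, so that protodeboronation or alkoxide-induced isomerisation of the angelate outruns carboxylation. A second failure mode is ionisation through the other C4–C5 rotamer, which would give the cis-fused lactone. The fallback sets out from 26 and returns at 28. Palladium-catalysed syn-1,4-addition of acetic acid to the vinyl epoxide (Pd(PPh3)4, AcOH, THF, rt; no base, so the boronate cannot couple with the allyl) gives the 6α-acetoxy-15-hydroxy alkenylboronate F1. Brief treatment with NaOMe in MeOH at 0 °C removes the acetate to the 6α,15-diol boronate F2, which is not isolated but treated with I2 at −78 °C to give the 11-iodo-6α,15-diol F3 by iododeboronation. Palladium-catalysed cyclocarbonylation (Pd(PPh3)4, CO 1 atm, Et3N, MeCN, 50 °C) then closes the α-methylene lactone from the C6 hydroxyl and gives 28; here the epoxide is consumed before an alkenyl halide meets zerovalent palladium.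

Step 12 (ring-closing metathesis). What may go wrong: strain in the bridged bicycle slows ring closure so that intermolecular metathesis (oligomerisation) takes over. The fallback sets out from 17 and 8 and returns at 21. The lithium aldolate of step 11 is protonated instead of mesylated, and the β-hydroxy lactone F4 (diastereomer mixture) is isolated. Ring-closing metathesis on F4 (second-generation Grubbs catalyst, toluene, high dilution), which has no trisubstituted alkene and a flexible sp3 C1–C10 bond, gives the macrocyclic β-hydroxy lactone F5. Mesylation (MsCl, Et3N) to the macrocyclic mesylate F6, which is not isolated, and E1cB elimination with DBU then install the C1=C10 alkene inside the ring and give 21.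

Step 10 (protoboration). What may go wrong: poor regiocontrol in the Cu–B addition, with boron delivered to the terminal carbon. The fallback sets out from 16 and returns at 17. Markovnikov hydroiodination of the alkyne with HI made in the flask (NaI, Me3SiCl, H2O, MeCN, 0 °C; the isolated alkene reacts much more slowly) gives the 2-iodo-1,4-diene lactone F7. Miyaura borylation (PdCl2(dppf), B2pin2, KOPh, toluene, 50 °C) converts it into 17.

**Further compounds**

F1 | step 16 | 6α-acetoxy-8β-angeloyloxy-14-(tert-butyldimethylsilyloxy)-15-hydroxy-11-(pinacolboryl)-12-norgermacra-1(10),4,11(13)-triene, centres as in 28 | CC(=O)O[C@@H]1/C=C(/CO)CC/C=C(/CO[Si](C)(C)C(C)(C)C)C[C@@H](OC(=O)/C(C)=C\C)[C@H]1C(=C)B1OC(C)(C)C(C)(C)O1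
F2 | step 16 | 8β-angeloyloxy-14-(tert-butyldimethylsilyloxy)-11-(pinacolboryl)-12-norgermacra-1(10),4,11(13)-triene-6α,15-diol, centres as in 28 | O[C@@H]1/C=C(/CO)CC/C=C(/CO[Si](C)(C)C(C)(C)C)C[C@@H](OC(=O)/C(C)=C\C)[C@H]1C(=C)B1OC(C)(C)C(C)(C)O1
F3 | step 16 | 8β-angeloyloxy-14-(tert-butyldimethylsilyloxy)-11-iodo-12-norgermacra-1(10),4,11(13)-triene-6α,15-diol, centres as in 28 | O[C@@H]1/C=C(/CO)CC/C=C(/CO[Si](C)(C)C(C)(C)C)C[C@@H](OC(=O)/C(C)=C\C)[C@H]1C(I)=C
F4 | step 12 | (5R)-3-{3-[(2R)-2-ethenyloxiran-2-yl]-1-hydroxypropyl}-5-[(3R)-2-(pinacolboryl)penta-1,4-dien-3-yl]oxolan-2-one, mixture at the two aldol centres | C=C[C@@H]([C@H]1CC(C(O)CC[C@@]2(C=C)CO2)C(=O)O1)C(=C)B1OC(C)(C)C(C)(C)O1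
F5 | step 12 | (4R,7R,8R)-4,15-epoxy-1-hydroxy-11-(pinacolboryl)-12-norgermacra-5,11(13)-dien-14,8-olide, 5Z, mixture at C1 and C10 | C=C(B1OC(C)(C)C(C)(C)O1)[C@H]1/C=C\[C@@]2(CO2)CCC(O)C3C[C@H]1OC3=O
F6 | step 12 | C1 methanesulfonate of F5 | C=C(B1OC(C)(C)C(C)(C)O1)[C@H]1/C=C\[C@@]2(CO2)CCC(OS(C)(=O)=O)C3C[C@H]1OC3=O
F7 | step 10 | (5R)-5-[(3S)-2-iodopenta-1,4-dien-3-yl]oxolan-2-one | C=C[C@@H]([C@H]1CCC(=O)O1)C(I)=C
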